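**Retrosyn­thetic overview**

1. Feature: in ring B (C5–C10) the angular methyl C20 on C10 stands beside C9, the side-chain carbon, which is alpha to the C8 carbinol carbon. That is the pattern left when a C9–C10 cyclopropane next to a C8 ketone is opened reductively, and ring B with its C8 oxygen is an anisole ring in disguise.
2. Target 26 ⇐ C3–Br by one SN2 inversion of an axial C3 carbinol, and C8 carbinol/C17 methyl from the 8(17)-methylene (epoxide, hydride) ⇐ 8-ketone 20 ⇐ C9–C11 alkylation of the C8/C9 enolate with iodide 17, which brings C13 from (R)-linalool.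
3. Enolate and C10 methyl ⇐ Li/NH3 opening of cyclopropyl ketone 10 ⇐ hydroxyl-directed Simmons–Smith cyclopropanation of octalin-8-ol 8 (forms C9–C20 and C10–C20).
4. 8 ⇐ 6-methoxy-2-tetralone by C4 gem-dimethylation, asymmetric ketone reduction (C3), Birch reduction, catalyst-controlled β,γ→α,β isomerisation (C5) and bulky-hydride 1,2-reduction (C8). C5 is not left to equilibration, because a silyloxy group beside the gem-dimethyl carbon is too weak a conformational anchor. The C3 oxygen is carried axial (cis to C5–H), so that a single inversion gives the equatorial bromide.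
5. Ring order: rings A and B come with the tetralone (ring B is dearomatised in step 4); the only ring closed is the cyclopropane (step 8), which is reopened in step 14.

Key step: step 8

Assumption: the quinine-derived amine of step 6 is taken to protonate C5 on the face cis to the C3 silyloxy group; if its sense is the opposite, the quinidine-derived pseudoenantiomer is used instead.

Labdane numbering is used for the decalin intermediates: ring A = C1–C5, C10; ring B = C5–C10; C20 = carbon on C10; C17 = carbon on C8; side chain C11–C16 on C9.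

**Route**

Step 1
Reactants: 1 6-methoxy-2-tetralone
Product: 2 6-methoxy-1,1-dimethyl-3,4-dihydronaphthalen-2(1H)-one
Conditions: NaH (2.2 equiv), MeI (2.3 equiv), THF, 0 °C → rt
Reagents that add atoms: iodomethane, CI
Why: Enolate alkylation at the benzylic, doubly activated C1, which remains the most acidic site after the first methylation and so takes both methyl groups.

Step 2
Reactants: 2 6-methoxy-1,1-dimethyl-3,4-dihydronaphthalen-2(1H)-one
Product: 3 (S)-6-methoxy-1,1-dimethyl-1,2,3,4-tetrahydronaphthalen-2-ol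
Conditions: (R)-1-methyl-3,3-diphenyltetrahydro-1H,3H-pyrrolo[1,2-c][1,3,2]oxazaborole (10 mol %), BH3·SMe2, THF, −20 °C; then MeOH
Reagents that add atoms: none
Why: Corey–Bakshi–Shibata reduction, in which the ketone binds the oxazaborolidine with the quaternary benzylic carbon as the large group and hydride goes to one face, which with the (R)-catalyst should give the (S)-carbinol (labdane C3).

Step 3
Reactants: 3 (S)-6-methoxy-1,1-dimethyl-1,2,3,4-tetrahydronaphthalen-2-ol
Product: 4 (S)-tert-butyl[(6-methoxy-1,1-dimethyl-1,2,3,4-tetrahydronaphthalen-2-yl)oxy]dimethylsilane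
Conditions: TBSOTf, 2,6-lutidine, CH2Cl2, 0 °C
Reagents that add atoms: tert-butyldimethylsilyl triflate, CC(C)(C)[Si](C)(C)OS(=O)(=O)C(F)(F)F
Why: Silyl triflate silylation of a hindered neopentyl secondary alcohol gives an ether that tolerates dissolving metal, hydride, base and peracid.

Step 4
Reactants: 4 (S)-tert-butyl[(6-methoxy-1,1-dimethyl-1,2,3,4-tetrahydronaphthalen-2-yl)oxy]dimethylsilane
Product: 5 (S)-tert-butyl[(6-methoxy-1,1-dimethyl-1,2,3,4,5,8-hexahydronaphthalen-2-yl)oxy]dimethylsilane
Conditions: Li, NH3 (l), THF, t-BuOH, −78 → −33 °C; then NH4Cl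
Reagents that add atoms: none
Why: Birch reduction of the anisole gives the 2,5-dihydroanisole that keeps the methoxy carbon and the two alkyl-bearing carbons on the remaining double bonds, while the non-benzylic silyl ether is inert.

Step 5
Reactants: 5 (S)-tert-butyl[(6-methoxy-1,1-dimethyl-1,2,3,4,5,8-hexahydronaphthalen-2-yl)oxy]dimethylsilane
Product: 6 (S)-6-(tert-butyldimethylsilyloxy)-5,5-dimethyl-3,4,5,6,7,8-hexahydronaphthalen-2(1H)-one
Conditions: oxalic acid, THF/MeOH/H2O, rt
Reagents that add atoms: water, O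
Why: Mild acid hydrolysis of the enol ether should stop at the β,γ-unsaturated ketone, because oxalic acid does not move the tetrasubstituted C5=C10 bond into conjugation.

Step 6
Reactants: 6 (S)-6-(tert-butyldimethylsilyloxy)-5,5-dimethyl-3,4,5,6,7,8-hexahydronaphthalen-2(1H)-one
Product: 7 (4aS,6S)-6-(tert-butyldimethylsilyloxy)-5,5-dimethyl-4,4a,5,6,7,8-hexahydronaphthalen-2(3H)-one
Conditions: 9-amino-9-deoxy-epi-quinine (20 mol %), 2-nitrobenzoic acid (40 mol %), toluene, −20 °C
Reagents that add atoms: none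
Why: Chiral primary-amine (iminium/dienamine) catalysed isomerisation of a Birch-derived β,γ-unsaturated ketone, in which the catalyst delivers the proton to C5 of the dienamine and so should set C5 kinetically with H cis to the C3 silyloxy group; the C3 centre guarantees enantiopurity and makes any C5 epimer a separable diastereomer.

Step 7
Reactants: 7 (4aS,6S)-6-(tert-butyldimethylsilyloxy)-5,5-dimethyl-4,4a,5,6,7,8-hexahydronaphthalen-2(3H)-one
Product: 8 (2R,4aS,6S)-6-(tert-butyldimethylsilyloxy)-5,5-dimethyl-2,3,4,4a,5,6,7,8-octahydronaphthalen-2-ol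
Conditions: LiBH(s-Bu)3, THF, −78 °C; then NaOH, H2O2
Reagents that add atoms: none
Why: 1,2-Reduction of the β,β-disubstituted enone by a bulky trialkylborohydride from the equatorial direction should give the pseudo-axial C8 alcohol trans to C5–H, the sense expected for ring-fused cyclohexenones that carry only hydrogen at the gamma ring-fusion carbon.

Step 8
Reactants: 8 (2R,4aS,6S)-6-(tert-butyldimethylsilyloxy)-5,5-dimethyl-2,3,4,4a,5,6,7,8-octahydronaphthalen-2-ol
Product: 9 (3S,5S,8R,9S,10S)-3-(tert-butyldimethylsilyloxy)-4,4-dimethyl-9,10-methanodecalin-8-ol (labdane numbering; cyclopropane CH2 = C20)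
Conditions: Et2Zn, CH2I2, CH2Cl2, 0 °C → rt
Reagents that add atoms: diiodomethane, ICI
Why: Et2Zn turns the C8 hydroxyl into a zinc alkoxide that binds the iodomethylzinc carbenoid and hands its methylene to the adjacent C9=C10 bond through the concerted butterfly transition state, so both new bonds (C9–C20 and C10–C20) form on the hydroxyl face. This is the hydroxyl-directed Simmons–Smith cyclopropanation of a cyclic allylic alcohol. The three-membered ring is closed by a concerted [2+1] methylene transfer across the alkene, with no discrete intermediate. The new stereocentres C9 and C10 are both fixed by the C8 carbinol through syn delivery, and because that hydroxyl is trans to C5–H, the C10–C20 bond (the future angular methyl) is trans to C5–H. The step needs facial selectivity only, and the substrate secures it: the hydroxyl is the sole Lewis-basic director on its face, the axial C3 silyl ether lies on the other face and does not coordinate, and C9=C10 is the only alkene.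

Step 9
Reactants: 9 (3S,5S,8R,9S,10S)-3-(tert-butyldimethylsilyloxy)-4,4-dimethyl-9,10-methanodecalin-8-ol
Product: 10 (3S,5S,9S,10S)-3-(tert-butyldimethylsilyloxy)-4,4-dimethyl-9,10-methanodecalin-8-one
Conditions: Dess–Martin periodinane, NaHCO3, CH2Cl2, rt
Reagents that add atoms: none
Why: Dess–Martin oxidation of the secondary cyclopropyl carbinol under buffered, non-acidic conditions avoids cyclopropylcarbinyl cation rearrangement.

Step 10
Reactants: 11 (R)-linalool
Product: 12 (R)-1-{[(3,7-dimethylocta-1,6-dien-3-yl)oxy]methyl}-4-methoxybenzene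
Conditions: NaH, 4-methoxybenzyl chloride, Bu4NI (cat.), DMF, 0 °C → rt
Reagents that add atoms: 4-methoxybenzyl chloride, COc1ccc(CCl)cc1
Why: Williamson etherification of the tertiary alkoxide with a benzylic halide leaves the stereocentre untouched and gives an ether orthogonal to the C3 silyl ether.

Step 11
Reactants: 12 (R)-1-{[(3,7-dimethylocta-1,6-dien-3-yl)oxy]methyl}-4-methoxybenzene
Product: 14 (R)-4-[(4-methoxybenzyl)oxy]-4-methylhex-5-enal, via secondary ozonide 13 (not isolated)
Conditions: O3, CH2Cl2, −78 °C, Sudan Red 7B end-point; then Me2S, −78 °C → rt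
Reagents that add atoms: ozone, [O-][O+]=O
Why: Ozonolysis, in which ozone attacks the electron-rich trisubstituted alkene much faster than the vinyl group or the anisyl ring, with the dye marking the end-point; reduction of the ozonide gives the aldehyde.

Step 12
Reactants: 14 (R)-4-[(4-methoxybenzyl)oxy]-4-methylhex-5-enal
Product: 15 (R)-4-[(4-methoxybenzyl)oxy]-4-methylhex-5-enoic acid
Conditions: NaClO2, NaH2PO4, 2-methylbut-2-ene, t-BuOH/H2O, rt
Reagents that add atoms: sodium chlorite, [Na+].[O-]Cl=O
Why: Pinnick oxidation takes the aldehyde to the acid while the scavenger protects the vinyl group and the ether.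

Step 13
Reactants: 15 (R)-4-[(4-methoxybenzyl)oxy]-4-methylhex-5-enoic acid
Product: 17 (R)-1-{[(5-iodo-3-methylpent-1-en-3-yl)oxy]methyl}-4-methoxybenzene, via thiohydroxamate ester 16 (not isolated)
Conditions: 1-hydroxypyridine-2(1H)-thione, DCC, 4-(dimethylamino)pyridine (cat.), CH2Cl2, dark, rt; then CHI3, hν, rt
Reagents that add atoms: iodoform, IC(I)I
Why: Barton decarboxylative iodination, in which the ester fragments under light to the primary radical, which abstracts iodine from iodoform far faster than it could close a four-membered ring onto the vinyl group.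

Step 14
Reactants: 10 (3S,5S,9S,10S)-3-(tert-butyldimethylsilyloxy)-4,4-dimethyl-9,10-methanodecalin-8-one; 17 (R)-1-{[(5-iodo-3-methylpent-1-en-3-yl)oxy]methyl}-4-methoxybenzene
Product: 20 (3S,5S,9S,10R,13R)-3-(tert-butyldimethylsilyloxy)-13-[(4-methoxybenzyl)oxy]-17-norlabd-14-en-8-one, via lithium enolate 18 (not isolated), via C9-epimeric ketone 19 (not isolated)
Conditions: Li (2.2 equiv), t-BuOH (1 equiv), NH3/THF, −78 °C; isoprene; NH3 evaporated; 17, DMPU, THF, −40 → 0 °C; then MeOH, NaOMe (cat.), rt
Reagents that add atoms: none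
Why: Dissolving-metal cleavage of the conjugated cyclopropyl ketone with enolate alkylation, in which electron transfer breaks C9–C20 (the cyclopropane bond aligned with the carbonyl π system) so that C20 becomes the C10 methyl trans to C5–H and the C8/C9 enolate forms regiospecifically, is C-alkylated by the primary iodide (axially, anti to C20) and is then equilibrated by methoxide to the equatorial C9 epimer.

Step 15
Reactants: 20 (3S,5S,9S,10R,13R)-3-(tert-butyldimethylsilyloxy)-13-[(4-methoxybenzyl)oxy]-17-norlabd-14-en-8-one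
Product: 21 (3S,5S,9R,10S,13R)-3-(tert-butyldimethylsilyloxy)-13-[(4-methoxybenzyl)oxy]labda-8(17),14-diene
Conditions: Ph3PCH3Br, KOt-Bu, toluene, 80 °C
Reagents that add atoms: methyltriphenylphosphonium bromide, C[P+](c1ccccc1)(c1ccccc1)c1ccccc1.[Br-]
Why: Wittig methylenation of the hindered C8 ketone, whose C9 centre is already in its thermodynamic configuration and so cannot be degraded by the basic ylide (the change of descriptors at C9 and C10 is a priority effect only).

Step 16
Reactants: 21 (3S,5S,9R,10S,13R)-3-(tert-butyldimethylsilyloxy)-13-[(4-methoxybenzyl)oxy]labda-8(17),14-diene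
Product: 22 (3S,5S,8S,9S,10R,13R)-3-(tert-butyldimethylsilyloxy)-8,17-epoxy-13-[(4-methoxybenzyl)oxy]labd-14-ene
Conditions: mCPBA, NaHCO3, CH2Cl2, 0 °C
Reagents that add atoms: 3-chloroperoxybenzoic acid, OOC(=O)c1cccc(Cl)c1
Why: Prilezhaev epoxidation of the 1,1-disubstituted alkene, which is more nucleophilic than the vinyl group, should occur from the face opposite the axial C10 methyl and place the epoxide oxygen equatorial.

Step 17
Reactants: 22 (3S,5S,8S,9S,10R,13R)-3-(tert-butyldimethylsilyloxy)-8,17-epoxy-13-[(4-methoxybenzyl)oxy]labd-14-ene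
Product: 23 (3S,5S,8S,9S,10R,13R)-3-(tert-butyldimethylsilyloxy)-13-[(4-methoxybenzyl)oxy]labd-14-en-8-ol
Conditions: LiAlH4, THF, 0 → 50 °C
Reagents that add atoms: none
Why: Hydride opens the spiro-epoxide at its primary carbon (SN2), leaving the equatorial tertiary C8 alcohol and the axial C17 methyl with the C8 configuration set in step 16.

Step 18
Reactants: 23 (3S,5S,8S,9S,10R,13R)-3-(tert-butyldimethylsilyloxy)-13-[(4-methoxybenzyl)oxy]labd-14-en-8-ol
Product: 24 (3S,5S,8S,9S,10R,13R)-13-[(4-methoxybenzyl)oxy]labd-14-ene-3,8-diol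
Conditions: Bu4NF, THF, 50 °C
Reagents that add atoms: none
Why: Fluoride cleavage of the silyl ether frees the axial C3 hydroxyl without touching the benzyl-type ether or the tertiary alcohol.

Step 19
Reactants: 24 (3S,5S,8S,9S,10R,13R)-13-[(4-methoxybenzyl)oxy]labd-14-ene-3,8-diol
Product: 25 (3R,5S,8S,9S,10R,13R)-3-bromo-13-[(4-methoxybenzyl)oxy]labd-14-en-8-ol
Conditions: CBr4, PPh3, pyridine, toluene, 0 → 60 °C
Reagents that add atoms: carbon tetrabromide, BrC(Br)(Br)Br
Why: Appel reaction, in which bromide displaces the axial C3 alkoxyphosphonium group with inversion to give the equatorial bromide, while the tertiary C8 hydroxyl is expected to be activated far more slowly.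

Step 20
Reactants: 25 (3R,5S,8S,9S,10R,13R)-3-bromo-13-[(4-methoxybenzyl)oxy]labd-14-en-8-ol
Product: 26 (3R,5S,8S,9S,10R,13R)-3-bromolabd-14-ene-8,13-diol
Conditions: 2,3-dichloro-5,6-dicyano-1,4-benzoquinone, CH2Cl2/pH 7 buffer, 0 °C
Reagents that add atoms: none
Why: Oxidative cleavage of the 4-methoxybenzyl ether through its benzylic cation and hemiacetal releases the tertiary allylic alcohol under neutral conditions that spare the alkyl bromide, the vinyl group and the C8 alcohol.

**Compound list**

1 | 6-methoxy-2-tetralone | COc1ccc2CC(=O)CCc2c1 | starting material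
2 | 6-methoxy-1,1-dimethyl-3,4-dihydronaphthalen-2(1H)-one | COc1ccc2c(c1)CCC(=O)C2(C)C | intermediate
3 | (S)-6-methoxy-1,1-dimethyl-1,2,3,4-tetrahydronaphthalen-2-ol | COc1ccc2c(c1)CC[C@H](O)C2(C)C | intermediate
4 | (S)-tert-butyl[(6-methoxy-1,1-dimethyl-1,2,3,4-tetrahydronaphthalen-2-yl)oxy]dimethylsilane | COc1ccc2c(c1)CC[C@H](O[Si](C)(C)C(C)(C)C)C2(C)C | intermediate
5 | (S)-tert-butyl[(6-methoxy-1,1-dimethyl-1,2,3,4,5,8-hexahydronaphthalen-2-yl)oxy]dimethylsilane | COC1=CCC2=C(C1)CC[C@H](O[Si](C)(C)C(C)(C)C)C2(C)C | intermediate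
6 | (S)-6-(tert-butyldimethylsilyloxy)-5,5-dimethyl-3,4,5,6,7,8-hexahydronaphthalen-2(1H)-one | O=C1CCC2=C(C1)CC[C@H](O[Si](C)(C)C(C)(C)C)C2(C)C | intermediate
7 | (4aS,6S)-6-(tert-butyldimethylsilyloxy)-5,5-dimethyl-4,4a,5,6,7,8-hexahydronaphthalen-2(3H)-one (C5–H cis to the C3 silyloxy group) | O=C1CC[C@H]2C(=C1)CC[C@H](O[Si](C)(C)C(C)(C)C)C2(C)C | intermediate
8 | (2R,4aS,6S)-6-(tert-butyldimethylsilyloxy)-5,5-dimethyl-2,3,4,4a,5,6,7,8-octahydronaphthalen-2-ol (octalin-8-ol; 8-OH trans to C5–H) | O[C@@H]1CC[C@H]2C(=C1)CC[C@H](O[Si](C)(C)C(C)(C)C)C2(C)C | intermediate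
9 | (3S,5S,8R,9S,10S)-3-(tert-butyldimethylsilyloxy)-4,4-dimethyl-9,10-methanodecalin-8-ol (cyclopropane CH2 cis to 8-OH, trans to C5–H) | O[C@@H]1CC[C@H]2[C@@]3(C[C@H]13)CC[C@H](O[Si](C)(C)C(C)(C)C)C2(C)C | intermediate
10 | (3S,5S,9S,10S)-3-(tert-butyldimethylsilyloxy)-4,4-dimethyl-9,10-methanodecalin-8-one | O=C1CC[C@H]2[C@@]3(C[C@H]13)CC[C@H](O[Si](C)(C)C(C)(C)C)C2(C)C | intermediate
11 | (R)-linalool | C=C[C@](C)(O)CCC=C(C)C | starting material
12 | (R)-1-{[(3,7-dimethylocta-1,6-dien-3-yl)oxy]methyl}-4-methoxybenzene | C=C[C@](C)(OCc1ccc(OC)cc1)CCC=C(C)C | intermediate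
13 | secondary ozonide (1,2,4-trioxolane) of the 6,7-alkene of 12 | C=C[C@](C)(OCc1ccc(OC)cc1)CCC1OOC(C)(C)O1 | intermediate
14 | (R)-4-[(4-methoxybenzyl)oxy]-4-methylhex-5-enal | C=C[C@](C)(OCc1ccc(OC)cc1)CCC=O | intermediate
15 | (R)-4-[(4-methoxybenzyl)oxy]-4-methylhex-5-enoic acid | C=C[C@](C)(OCc1ccc(OC)cc1)CCC(=O)O | intermediate
16 | 2-thioxopyridin-1(2H)-yl (R)-4-[(4-methoxybenzyl)oxy]-4-methylhex-5-enoate | C=C[C@](C)(OCc1ccc(OC)cc1)CCC(=O)On1ccccc1=S | intermediate
17 | (R)-1-{[(5-iodo-3-methylpent-1-en-3-yl)oxy]methyl}-4-methoxybenzene | C=C[C@](C)(OCc1ccc(OC)cc1)CCI | intermediate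
18 | lithium C8/C9 enolate of the 3-silyloxy-4,4,10-trimethyl-trans-decalin-8-one (C10 methyl trans to C5–H) | [Li+].[O-]C1=C[C@]2(C)CC[C@H](O[Si](C)(C)C(C)(C)C)C(C)(C)[C@H]2CC1 | intermediate
19 | (3S,5S,9R,10R,13R)-3-(tert-butyldimethylsilyloxy)-13-[(4-methoxybenzyl)oxy]-17-norlabd-14-en-8-one (side chain axial) | C=C[C@](C)(OCc3ccc(OC)cc3)CC[C@@H]1[C@]2(C)CC[C@H](O[Si](C)(C)C(C)(C)C)C(C)(C)[C@H]2CCC1=O | intermediate
20 | (3S,5S,9S,10R,13R)-3-(tert-butyldimethylsilyloxy)-13-[(4-methoxybenzyl)oxy]-17-norlabd-14-en-8-one (side chain equatorial) | C=C[C@](C)(OCc3ccc(OC)cc3)CC[C@H]1[C@]2(C)CC[C@H](O[Si](C)(C)C(C)(C)C)C(C)(C)[C@H]2CCC1=O | intermediate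
21 | (3S,5S,9R,10S,13R)-3-(tert-butyldimethylsilyloxy)-13-[(4-methoxybenzyl)oxy]labda-8(17),14-diene | C=C[C@](C)(OCc3ccc(OC)cc3)CC[C@H]1[C@]2(C)CC[C@H](O[Si](C)(C)C(C)(C)C)C(C)(C)[C@H]2CCC1=C | intermediate
22 | (3S,5S,8S,9S,10R,13R)-3-(tert-butyldimethylsilyloxy)-8,17-epoxy-13-[(4-methoxybenzyl)oxy]labd-14-ene (epoxide oxygen equatorial) | C=C[C@](C)(OCc3ccc(OC)cc3)CC[C@H]1[C@]2(C)CC[C@H](O[Si](C)(C)C(C)(C)C)C(C)(C)[C@H]2CC[C@@]12CO2 | intermediate
23 | (3S,5S,8S,9S,10R,13R)-3-(tert-butyldimethylsilyloxy)-13-[(4-methoxybenzyl)oxy]labd-14-en-8-ol | C=C[C@](C)(OCc3ccc(OC)cc3)CC[C@H]1[C@]2(C)CC[C@H](O[Si](C)(C)C(C)(C)C)C(C)(C)[C@H]2CC[C@]1(C)O | intermediate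
24 | (3S,5S,8S,9S,10R,13R)-13-[(4-methoxybenzyl)oxy]labd-14-ene-3,8-diol (3-OH axial) | C=C[C@](C)(OCc3ccc(OC)cc3)CC[C@H]1[C@]2(C)CC[C@H](O)C(C)(C)[C@H]2CC[C@]1(C)O | intermediate
25 | (3R,5S,8S,9S,10R,13R)-3-bromo-13-[(4-methoxybenzyl)oxy]labd-14-en-8-ol (3-Br equatorial) | C=C[C@](C)(OCc3ccc(OC)cc3)CC[C@H]1[C@]2(C)CC[C@@H](Br)C(C)(C)[C@H]2CC[C@]1(C)O | intermediate
26 | (3R,5S,8S,9S,10R,13R)-3-bromolabd-14-ene-8,13-diol | C=C[C@](C)(O)CC[C@H]1[C@]2(C)CC[C@@H](Br)C(C)(C)[C@H]2CC[C@]1(C)O | target

**Step count and risks**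

Total steps: 20. Longest linear sequence: 16 (steps 1–9 and 14–20).

The three steps most likely to fail:

Step 19. Bromide must approach C3 from the rear of an axial leaving group that sits beside the quaternary C4, so the displacement is slow. The activated alcohol may instead lose a proton from C2 or undergo a 1,2-methyl shift, and the tertiary C8 hydroxyl may be activated in the meantime. The fallback replaces the one-pot oxyphosphonium route by a two-stage activation and displacement. It sets out from 24: ClCH2SO2Cl and pyridine at 0 °C sulfonylate only the secondary hydroxyl and give the chloromethanesulfonate F9, an isolable electrophile that is less prone to ionise. LiBr in DMPU (or Bu4NBr in toluene) at 60–80 °C then displaces it with inversion, and the route is rejoined at 25.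

Step 14. C-alkylation of the hindered C9 enolate by an unactivated primary iodide may be slower than proton transfer between enolate and product. That would lead to enolate migration towards C7, double alkylation and recovery of reduced but unalkylated ketone. The fallback forms the C9–C11 bond by an aldol reaction, which is much faster than alkylation. Aldehyde 14 is converted with TMSCl, NaI and Et3N into the silyl enol ether F5, whose selective ozonolysis (Me2S work-up) gives the one-carbon-shorter aldehyde F6. The fallback then sets out from 10: the enolate 18 is generated as in step 14 and trapped at −78 °C with F6 to give the β-hydroxy ketone F7. MsCl/Et3N followed by DBU gives the alkylidene ketone F8. Conjugate reduction with LiBH(s-Bu)3 and NaOMe equilibration then return the route to 20.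

Step 6. Facial selectivity in the γ-protonation may be poor at a carbon flanked by the gem-dimethyl group, and C5 may epimerise afterwards through a re-formed dienamine. The fallback sets C5 by hydroxyl-directed hydrogenation instead of protonation. It sets out from 6: Bu4NF gives the hydroxy ketone F1, and H2 with [Ir(cod)(PCy3)(py)]PF6 in CH2Cl2 delivers both hydrogens to C5 and C10 from the face of the C3 hydroxyl to give the cis-fused decalone F2. TBSOTf/2,6-lutidine gives the silyl ether F3. TMSCl, NaI and Et3N give the thermodynamic silyl enol ether F4, expected towards C9 for a cis-fused 2-decalone. Saegusa oxidation with Pd(OAc)2 in MeCN then restores the C9=C10 enone, and the route is rejoined at 7.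

Further compounds
F1 | step 6 | (S)-6-hydroxy-5,5-dimethyl-3,4,5,6,7,8-hexahydronaphthalen-2(1H)-one | O=C1CCC2=C(C1)CC[C@H](O)C2(C)C
F2 | step 6 | cis-fused 3-hydroxy-4,4-dimethyldecalin-8-one (labdane numbering; H5 and H10 cis to 3-OH) | O=C1CC[C@H]2[C@@H](C1)CC[C@H](O)C2(C)C
F3 | step 6 | tert-butyldimethylsilyl ether of F2 | O=C1CC[C@H]2[C@@H](C1)CC[C@H](O[Si](C)(C)C(C)(C)C)C2(C)C
F4 | step 6 | C8/C9 trimethylsilyl enol ether of F3 | C[Si](C)(C)OC1=C[C@H]2CC[C@H](O[Si](C)(C)C(C)(C)C)C(C)(C)[C@H]2CC1
F5 | step 14 | trimethylsilyl enol ether of aldehyde 14 (E/Z mixture) | C=C[C@](C)(OCc1ccc(OC)cc1)CC=CO[Si](C)(C)C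
F6 | step 14 | (R)-3-[(4-methoxybenzyl)oxy]-3-methylpent-4-enal | C=C[C@](C)(OCc1ccc(OC)cc1)CC=O
F7 | step 14 | 11-hydroxy derivative of ketone 20 (aldol adduct, mixture at C9 and C11) | C=C[C@](C)(OCc3ccc(OC)cc3)CC(O)C1[C@]2(C)CC[C@H](O[Si](C)(C)C(C)(C)C)C(C)(C)[C@H]2CCC1=O
F8 | step 14 | 9(11)-alkylidene ketone from dehydration of F7 | C=C[C@](C)(OCc3ccc(OC)cc3)CC=C1[C@]2(C)CC[C@H](O[Si](C)(C)C(C)(C)C)C(C)(C)[C@H]2CCC1=O
F9 | step 19 | 3-O-chloromethanesulfonate of diol 24 | C=C[C@](C)(OCc3ccc(OC)cc3)CC[C@H]1[C@]2(C)CC[C@H](OS(=O)(=O)CCl)C(C)(C)[C@H]2CC[C@]1(C)O
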